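Structural features

The target is a biflavonoid. A flavanone unit (rings A, C and B; atoms unprimed, ring B primed) is bonded through C3 to C8'' of a flavone unit of the apigenin type (atoms double-primed, its 2-aryl ring triple-primed), and O7'' carries a hydrogen sulfate. The only stereocentres are C2 (R) and C3 (S), adjacent in ring C and trans. C2 bears the ring oxygen O1 and the 4-hydroxyphenyl group; C3 bears the flavonyl group and lies alpha to the C4 ketone. C3–H is acidic, so the trans relation is under thermodynamic control, whereas C2 is lost only if ring C opens by retro-oxa-Michael reaction; the absolute configuration at C2 is therefore the real stereochemical problem. The fragile groups are the aryl sulfate monoester (acid, heat), the flavanone ring (base), the reducible flavone enone, and five free phenols from which O7''–H must be told apart. The main constitutional difficulty is the C3–C8'' bond, which joins a tertiary sp3 carbon to an aryl carbon flanked by O7'' and O1'', right next to C2. The key step exploits that C4 is an aryl ketone carbon bonded to C4a and C3 while C2 hangs on ring A through O1: C4–C4a–C8a–O1 is a salicylaldehyde unit, and C3 with C2 is an alpha-aryloxy ketone whose alpha carbon (C2) is stereolabile before ring closure.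

Logic of the disconnections

18 ⇒ 17. Cut: the five O–CH2Ph bonds at O5, O7, O4', O5'' and O4''' (retrosynthetic benzylation). Reason: the sulfate must be in place before the phenols are bared, and hydrogenolysis unmasks five phenols at once under neutral conditions. Gain: a lipophilic penultimate compound that can be purified on silica. Demand: the forward step must spare the O–S bond, the cyclic benzylic C2–O1 bond and the C2''=C3'' bond.

17 ⇒ 16. Cut: O7''–S. Reason: the sulfate is the most fragile group and goes on last among the bond-forming events. Gain: the only ionic group is removed. Demand: 16 may have one free hydroxyl only, and the sulfating agent must reach a phenol ortho to the bulky C3 substituent.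

16 ⇒ 15. Cut: the O7''–CH2 bond of an acetal. Reason: an acetal on O7'' is orthogonal to the benzyl ethers and marks the sulfation site from the start. Gain: one protecting-group pattern serves the whole route. Demand: the acid used must not open ring C.

15 ⇒ 13. Retrosynthetic addition of a hydroxyl at C3 (forward: C3–O cleavage). Reason: with the hydroxyl, C3 becomes the carbinol carbon of an alpha-hydroxy ketone, the retron of a benzoin reaction. Gain: the C3 configuration need not be controlled, since it is erased. Demand: the reductive cleavage must act on the ring C ketol and not on the flavone, must leave C2 alone, and C3 must settle trans.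

13 ⇒ 12. Cut: C3–C4. Reason: this is the only ring C bond whose formation can use the stereolability of C2. Gain: ring C is opened and both stereocentres vanish as problems of synthesis, 12 being acyclic at this site and racemic. Demand: a chiral acyl anion catalyst must close the ring faster than the enolate of 12 undergoes aldol reaction, and must take one C2 enantiomer only.

12 ⇒ 9 + 11. Cut: O1–C2. Reason: an alpha-halo ketone and a phenol are the natural partners. Gain: two fragments of similar size, ring A with the aldehyde in 11 and the rest in 9. Demand: O-alkylation without aldol closure onto the aldehyde.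

9 ⇒ 7. Cut: C2–Br. Reason: the benzylic methylene of 7 is the only enolisable site. Demand: bromination at carbon alpha to the ketone and not on the electron-rich rings, without acid that would cleave the acetal.

7 ⇒ 4 + 5. Cut: C8''–C(=O) and C(=O)–CH2, with carbon monoxide as the future C3. Reason: the congested aryl–carbon bond is made at an sp2 acyl carbon rather than at an sp3 centre. Gain: the flavone half and ring B are separated. Demand: CO insertion must beat direct coupling at a di-ortho-substituted aryl iodide.

4 ⇒ 3. Cut: C8''–I. Demand: iodination at C8'' and not at C6''.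

3 ⇒ 2. Cut: O5''–CH2Ph and O4'''–CH2Ph. Demand: alkylation of the chelated hydroxyl at O5''.

2 ⇒ 1. Cut: O7''–CH2OMe. Demand: etherification of the most acidic of three phenols only.

11 ⇒ 10. Cut: two O–CH2Ph bonds. Demand: the hydroxyl hydrogen-bonded to the aldehyde must stay free.

Other disconnections considered

Alternative 1: The cut removes the flavone pyranone ring (C4a''–C4'', C4''–C3'', O1''–C2''). In the forward sense the iodoresorcinol A1, a (2R,3S)-3-aryl flavanone with a 4-benzyloxy-2,6-dihydroxy-3-iodophenyl group at C3, would be coupled with carbon monoxide and 1-(benzyloxy)-4-ethynylbenzene A2 under palladium catalysis (carbonylative Sonogashira coupling, then 6-endo closure of the ortho-hydroxy ynone) to the free 7''-phenol A3.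
- In its favour: A3 is the same compound as 16, so the endgame would shrink to sulfation and hydrogenolysis. The hydroxyl not used in the annulation is automatically O7''–H, so no acetal is needed. The flavone never meets the organozinc, carbene or SmI2 steps. Carbonylative flavone annulation is a well-documented reaction type.
- Against it: the cut leaves the real problem untouched. A1 already contains both stereocentres and the congested C3–aryl bond, and would need its own stereocontrolled arylation of a flavanone. Iodination of the resorcinol ring would compete with the equally activated ring A. The annulation needs amine base, CO and heat on a substrate whose C3–H is acidic and whose ring C can open, and 5-exo closure to an aurone would compete.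
- Comparison: on protecting-group economy and on chemoselectivity towards the flavone this plan is better than the chosen one, and its key step has the stronger precedent. On structure it solves the easy ring and postpones ring C and C2. It is two steps shorter after the key step, but the way to A1 is open and probably longer than the eight steps to 12.

Alternative 2: The cut takes O1–C2 and C3–C4 together. Aldehyde 11 and trimethyl orthoformate would form a 4-methoxy ortho-quinone methide under a chiral phosphoric acid, which would add to the (E)-8-styrylflavone A4 (O7'' as 2,2,2-trichloroethyl sulfate) to give the all-trans (2R,3R,4R)-4-methoxychroman A5.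
- In its favour: it is the most convergent plan. Both ring C bonds and both stereocentres form in one step, the trans relation comes from the alkene geometry, and the sulfate travels as a neutral diester.
- Against it: the reaction type is established for styrenes and other electron-rich terminal alkenes. A4 is a 1,2-diaryl alkene whose flavonyl group is di-ortho-substituted and twisted, so reactivity and regiochemistry (which benzylic cation is formed) would be less secure, and a stepwise cationic path could leak to cis. C4 would arrive at the wrong oxidation level, and turning the methyl ether into the ketone in the presence of five benzyl ethers would add two delicate steps. The sulfate diester would have to survive acid and oxidant.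
- Comparison: on direct control of the C2/C3 relation it is better than the chosen plan, and it equals it in using 11 unchanged. Mechanistically an intermolecular cycloaddition on a hindered stilbene is less certain than an intramolecular closure. The step count would be about equal.

Alternative 3: The cut takes O1–C8a, C4–C4a and O1–C2. The acid A6, a 2-(flavon-8-yl)-3-methoxyacrylic acid, would meet the aryne released by CsF from the silyl triflate A7. The carboxylate oxygen and then the acyl carbon would add across the aryne, and the phenoxide would displace methoxide to give the 3-(flavon-8-yl)chromone A8.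
- In its favour: the 3-benzyloxy group of the aryne fixes the regiochemistry, no addition to a hindered ketone is needed, and there is no aldol competition. As a ring closure it is at least the equal of the chosen step.
- Against it: A8 is flat. It has no C2 aryl group and no stereocentre, so ring B and both stereocentres would have to come from an asymmetric conjugate arylation of a chromone that carries a di-ortho-substituted aryl group at the alpha position, well outside the usual scope. The flavone in A8 is a second acceptor. A6 and A7 each need several steps.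
- Comparison: on structure it defers what the chosen plan solves in its key step. After the key step it needs four steps (conjugate arylation, acetal removal, sulfation, hydrogenolysis), equal to the chosen plan. Before the key step it would be longer.

Key step: step 8

Assumption: 17 and 18 are written as hydrogen sulfates, as the target is drawn; in practice they would be handled as sodium salts, which changes no bond-forming event.

Step 1
Reactants: 1 apigenin
Product: 2 7-O-(methoxymethyl)apigenin
Conditions: MOMCl (1.05 equiv), K2CO3 (1.1 equiv), DMF, 0 °C to rt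
Reagents that add atoms: chloromethyl methyl ether, COCCl
Why: Williamson etherification; O7–H is the most acidic phenol, O5–H is tied up in a hydrogen bond to C4=O and O4'–H is less acidic, so one equivalent of weak base and electrophile should alkylate O7 preferentially, the 7,4'-bis ether being removable by chromatography.

Step 2
Reactants: 2 7-O-(methoxymethyl)apigenin
Product: 3 5,4'-di-O-benzyl-7-O-(methoxymethyl)apigenin
Conditions: BnBr (3 equiv), K2CO3 (4 equiv), DMF, 70 °C
Reagents that add atoms: benzyl bromide, BrCc1ccccc1
Why: Exhaustive Williamson benzylation; heating in DMF should overcome the chelation of O5–H, and the acetal is inert to base.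

Step 3
Reactants: 3 5,4'-di-O-benzyl-7-O-(methoxymethyl)apigenin
Product: 4 8-iodo-5,4'-di-O-benzyl-7-O-(methoxymethyl)apigenin
Conditions: NIS (1.2 equiv), DMF, rt to 45 °C, dark
Reagents that add atoms: N-iodosuccinimide, O=C1CCC(=O)N1I
Why: Electrophilic aromatic iodination; with O5 and O7 both etherified, C8 (ortho to O7, para to O5) is the usual site of halogenation of 5,7-dialkoxyflavones, C6 being flanked by two alkoxy groups, and the neutral medium keeps the acetal.

Step 4
Reactants: 4 8-iodo-5,4'-di-O-benzyl-7-O-(methoxymethyl)apigenin; 5 4-(benzyloxy)benzyl chloride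
Product: 7 8-{[4-(benzyloxy)phenyl]acetyl}-5,4'-di-O-benzyl-7-O-(methoxymethyl)apigenin, via 4-(benzyloxy)benzylzinc chloride 6 (not isolated)
Conditions: 5, activated Zn dust, LiCl, THF, 25 °C; then 4, Pd(PPh3)4 (5 mol %), CO (1 atm), THF, 50 °C
Reagents that add atoms: carbon monoxide, [C-]#[O+]
Why: Zinc insertion into the benzylic chloride followed by carbonylative Negishi coupling; zerovalent palladium adds to the aryl iodide, CO insertion gives the aroyl palladium (favoured at a di-ortho-substituted aryl), and transmetalation with reductive elimination should give the aryl benzyl ketone. The flavone carbonyl, the acetal and the benzyl ethers are inert to a benzylzinc halide.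

Step 5
Reactants: 7 8-{[4-(benzyloxy)phenyl]acetyl}-5,4'-di-O-benzyl-7-O-(methoxymethyl)apigenin
Product: 9 racemic 8-{bromo[4-(benzyloxy)phenyl]acetyl}-5,4'-di-O-benzyl-7-O-(methoxymethyl)apigenin, via lithium enolate 8 (not isolated)
Conditions: LiN(SiMe3)2 (1.1 equiv), THF, −78 °C; then cannulated into NBS (1.05 equiv), THF, −78 °C; NH4Cl aq
Reagents that add atoms: N-bromosuccinimide, O=C1CCC(=O)N1Br
Why: Alpha-bromination of a preformed ketone enolate; the benzylic methylene is the only acidic site, the enolate should react with NBS at −78 °C far faster than the electron-rich rings do, and no acid is set free that could cleave the acetal.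

Step 6
Reactants: 10 2,4,6-trihydroxybenzaldehyde
Product: 11 2,4-bis(benzyloxy)-6-hydroxybenzaldehyde
Conditions: BnBr (2.1 equiv), K2CO3 (2.2 equiv), DMF, 0 °C to rt
Reagents that add atoms: benzyl bromide, BrCc1ccccc1
Why: Williamson benzylation; once the para and one ortho hydroxyl are etherified, the last hydroxyl is locked in a hydrogen bond to the aldehyde and should resist alkylation at rt.

Step 7
Reactants: 9 racemic 8-{bromo[4-(benzyloxy)phenyl]acetyl}-5,4'-di-O-benzyl-7-O-(methoxymethyl)apigenin; 11 2,4-bis(benzyloxy)-6-hydroxybenzaldehyde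
Product: 12 racemic 2,4-bis(benzyloxy)-6-{1-[4-(benzyloxy)phenyl]-2-oxo-2-[5,4'-di-O-benzyl-7-O-(methoxymethyl)apigenin-8-yl]ethoxy}benzaldehyde
Conditions: K2CO3 (1.5 equiv), DMF, 0 °C to rt
Reagents that add atoms: none
Why: SN2 displacement of an activated alpha-keto benzylic bromide by the phenoxide (Williamson etherification); at rt the reaction should stop at the ether, since the Rap–Stoermer-type aldol onto the deactivated trialkoxybenzaldehyde needs heat and has no dehydration outlet at a quaternary carbon.

Step 8
Reactants: 12 racemic 2,4-bis(benzyloxy)-6-{1-[4-(benzyloxy)phenyl]-2-oxo-2-[5,4'-di-O-benzyl-7-O-(methoxymethyl)apigenin-8-yl]ethoxy}benzaldehyde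
Product: 13 (2S,3R)-3-hydroxy-3-[5,4'-di-O-benzyl-7-O-(methoxymethyl)apigenin-8-yl]-5,7,4'-tri-O-benzylnaringenin (C2 aryl and C3 flavonyl trans)
Conditions: (5aR,10bS)-2-(pentafluorophenyl)-5a,10b-dihydro-4H,6H-indeno[2,1-b][1,2,4]triazolo[4,3-d][1,4]oxazin-2-ium tetrafluoroborate (10 mol %, or its antipode as a model study dictates), Et3N (1.0 equiv), toluene, 25 °C
Reagents that add atoms: none
Why: This is an intramolecular crossed aldehyde–ketone benzoin reaction under chiral triazolylidene catalysis with dynamic kinetic resolution, the closest known type being the carbene-catalysed cyclisation of 2-(2-oxoalkoxy)benzaldehydes to 3-hydroxychroman-4-ones. The carbene adds to the aldehyde carbon (future C4), proton transfer gives the Breslow intermediate, its nucleophilic carbon attacks the ketone carbon (future C3), and collapse of the adduct releases the carbene and leaves the C4 ketone and the C3 carbinol. Ring C closes in the 6-exo-trig mode, the former ketone oxygen staying outside the new ring. C2 is not created but selected: in 12 its hydrogen is flanked by the ketone, the aryl ring and the ether oxygen, so Et3N should interconvert the enantiomers through the enolate faster than either cyclises, and after closure C2 is beta to the new ketone and no longer enolisable. C3 is set by the catalyst, whose aminoindanol backbone shields one face of the Breslow intermediate and so decides which ketone face is attacked. C2 follows from C3 through the chair-like transition state, in which the C2 aryl group sits pseudo-equatorial and anti to the flavonyl group, so only one enantiomer of 12 fits the ketone face that the catalyst prefers. The chemoselectivity needed is acyl anion addition ahead of the 5-exo aldol of the same enolate onto the aldehyde, which the electron-poor N-aryl triazolium (usable with a weak amine base) and the poorly electrophilic trialkoxybenzaldehyde should favour. Any minor diastereomer must be removed by chromatography before the next step, because with catalyst control at C3 it would carry the opposite C2 configuration.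

Step 9
Reactants: 13 (2S,3R)-3-hydroxy-3-[5,4'-di-O-benzyl-7-O-(methoxymethyl)apigenin-8-yl]-5,7,4'-tri-O-benzylnaringenin
Product: 15 (2R,3S)-3-[5,4'-di-O-benzyl-7-O-(methoxymethyl)apigenin-8-yl]-5,7,4'-tri-O-benzylnaringenin, via samarium enolate 14 (not isolated)
Conditions: SmI2 (2.5 equiv), THF–MeOH (10:1), −78 °C; NH4Cl aq; then Et3N (0.2 equiv), CH2Cl2, rt
Reagents that add atoms: none
Why: Reductive cleavage of an alpha-hydroxy ketone by SmI2; two electron transfers to the chelated ketol expel hydroxide and give the enolate of trivalent samarium, which methanol protonates at C3. Because C3 is alpha to the ketone, brief amine treatment should settle it in the diequatorial trans (3S) arrangement; C2 is untouched, its descriptor changing from S to R only because C3 drops in priority.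

Step 10
Reactants: 15 (2R,3S)-3-[5,4'-di-O-benzyl-7-O-(methoxymethyl)apigenin-8-yl]-5,7,4'-tri-O-benzylnaringenin
Product: 16 (2R,3S)-3-(5,4'-di-O-benzylapigenin-8-yl)-5,7,4'-tri-O-benzylnaringenin
Conditions: HCl (2 M), MeOH–THF (1:1), 40 °C
Reagents that add atoms: none
Why: Acid-catalysed acetal exchange should remove the methoxymethyl group as dimethoxymethane; benzyl ethers and the flavanone tolerate dilute acid, and C3 is already in its thermodynamic arrangement.

Step 11
Reactants: 16 (2R,3S)-3-(5,4'-di-O-benzylapigenin-8-yl)-5,7,4'-tri-O-benzylnaringenin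
Product: 17 (2R,3S)-3-(5,4'-di-O-benzyl-7-O-sulfoapigenin-8-yl)-5,7,4'-tri-O-benzylnaringenin
Conditions: SO3·pyridine (5 equiv), pyridine, rt to 40 °C; NaHCO3 aq
Reagents that add atoms: sulfur trioxide–pyridine complex, [O-]S(=O)(=O)[n+]1ccccc1
Why: O-Sulfation of a phenol with an amine–sulfur trioxide complex; O7''–H is the only hydroxyl, so no selectivity is required, and excess reagent should make up for the ortho substituent.

Step 12
Reactants: 17 (2R,3S)-3-(5,4'-di-O-benzyl-7-O-sulfoapigenin-8-yl)-5,7,4'-tri-O-benzylnaringenin
Product: 18 (2R,3S)-3-(7-O-sulfoapigenin-8-yl)naringenin (CNP0271389.1)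
Conditions: H2 (1 atm), Pd(OH)2/C, THF–MeOH (1:1), rt
Reagents that add atoms: none
Why: Catalytic hydrogenolysis of the five benzyl ethers; aryl sulfate salts, the flavone double bond and the cyclic benzylic C2–O1 bond are normally kept under neutral low-pressure conditions, and neither stereocentre takes part.

Compound list

1 | apigenin | O=c1cc(-c2ccc(O)cc2)oc2cc(O)cc(O)c12 | starting material
2 | 7-O-(methoxymethyl)apigenin | O=c1cc(-c2ccc(O)cc2)oc2cc(OCOC)cc(O)c12 | intermediate
3 | 5,4'-di-O-benzyl-7-O-(methoxymethyl)apigenin | O=c1cc(-c2ccc(OCc3ccccc3)cc2)oc2cc(OCOC)cc(OCc3ccccc3)c12 | intermediate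
4 | 8-iodo-5,4'-di-O-benzyl-7-O-(methoxymethyl)apigenin | O=c1cc(-c2ccc(OCc3ccccc3)cc2)oc2c(I)c(OCOC)cc(OCc3ccccc3)c12 | intermediate
5 | 4-(benzyloxy)benzyl chloride | ClCc1ccc(OCc2ccccc2)cc1 | starting material
6 | 4-(benzyloxy)benzylzinc chloride | Cl[Zn]Cc1ccc(OCc2ccccc2)cc1 | intermediate (not isolated)
7 | 8-{[4-(benzyloxy)phenyl]acetyl}-5,4'-di-O-benzyl-7-O-(methoxymethyl)apigenin | O=C(Cc1ccc(OCc2ccccc2)cc1)c1c(OCOC)cc(OCc2ccccc2)c2c(=O)cc(-c3ccc(OCc4ccccc4)cc3)oc12 | intermediate
8 | lithium (Z)-enolate of 7 (geometry immaterial) | [Li+].[O-]/C(=C\c1ccc(OCc2ccccc2)cc1)c1c(OCOC)cc(OCc2ccccc2)c2c(=O)cc(-c3ccc(OCc4ccccc4)cc3)oc12 | intermediate (not isolated)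
9 | racemic 8-{bromo[4-(benzyloxy)phenyl]acetyl}-5,4'-di-O-benzyl-7-O-(methoxymethyl)apigenin | O=C(C(Br)c1ccc(OCc2ccccc2)cc1)c1c(OCOC)cc(OCc2ccccc2)c2c(=O)cc(-c3ccc(OCc4ccccc4)cc3)oc12 | intermediate
10 | 2,4,6-trihydroxybenzaldehyde | O=Cc1c(O)cc(O)cc1O | starting material
11 | 2,4-bis(benzyloxy)-6-hydroxybenzaldehyde | O=Cc1c(O)cc(OCc2ccccc2)cc1OCc1ccccc1 | intermediate
12 | racemic 2,4-bis(benzyloxy)-6-{1-[4-(benzyloxy)phenyl]-2-oxo-2-[5,4'-di-O-benzyl-7-O-(methoxymethyl)apigenin-8-yl]ethoxy}benzaldehyde | O=Cc1c(OCc2ccccc2)cc(OCc2ccccc2)cc1OC(c1ccc(OCc2ccccc2)cc1)C(=O)c1c(OCOC)cc(OCc2ccccc2)c2c(=O)cc(-c3ccc(OCc4ccccc4)cc3)oc12 | intermediate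
13 | (2S,3R)-3-hydroxy-3-[5,4'-di-O-benzyl-7-O-(methoxymethyl)apigenin-8-yl]-5,7,4'-tri-O-benzylnaringenin | O=C1c2c(OCc3ccccc3)cc(OCc3ccccc3)cc2O[C@@H](c2ccc(OCc3ccccc3)cc2)[C@]1(O)c1c(OCOC)cc(OCc2ccccc2)c2c(=O)cc(-c3ccc(OCc4ccccc4)cc3)oc12 | intermediate
14 | diiodosamarium 3,4-enolate of 15, (2S) | [Sm+3].[I-].[I-].[O-]C1=C(c2c(OCOC)cc(OCc3ccccc3)c3c(=O)cc(-c4ccc(OCc5ccccc5)cc4)oc23)[C@H](c2ccc(OCc3ccccc3)cc2)Oc2cc(OCc3ccccc3)cc(OCc3ccccc3)c12 | intermediate (not isolated)
15 | (2R,3S)-3-[5,4'-di-O-benzyl-7-O-(methoxymethyl)apigenin-8-yl]-5,7,4'-tri-O-benzylnaringenin | O=C1c2c(OCc3ccccc3)cc(OCc3ccccc3)cc2O[C@@H](c2ccc(OCc3ccccc3)cc2)[C@@H]1c1c(OCOC)cc(OCc2ccccc2)c2c(=O)cc(-c3ccc(OCc4ccccc4)cc3)oc12 | intermediate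
16 | (2R,3S)-3-(5,4'-di-O-benzylapigenin-8-yl)-5,7,4'-tri-O-benzylnaringenin | O=C1c2c(OCc3ccccc3)cc(OCc3ccccc3)cc2O[C@@H](c2ccc(OCc3ccccc3)cc2)[C@@H]1c1c(O)cc(OCc2ccccc2)c2c(=O)cc(-c3ccc(OCc4ccccc4)cc3)oc12 | intermediate
17 | (2R,3S)-3-(5,4'-di-O-benzyl-7-O-sulfoapigenin-8-yl)-5,7,4'-tri-O-benzylnaringenin (hydrogen sulfate) | O=C1c2c(OCc3ccccc3)cc(OCc3ccccc3)cc2O[C@@H](c2ccc(OCc3ccccc3)cc2)[C@@H]1c1c(OS(=O)(=O)O)cc(OCc2ccccc2)c2c(=O)cc(-c3ccc(OCc4ccccc4)cc3)oc12 | intermediate
18 | (2R,3S)-3-(7-O-sulfoapigenin-8-yl)naringenin, 8-[(2R,3S)-5,7-dihydroxy-2-(4-hydroxyphenyl)-4-oxochroman-3-yl]-5-hydroxy-2-(4-hydroxyphenyl)-4-oxo-4H-chromen-7-yl hydrogen sulfate | O=C1c2c(O)cc(O)cc2O[C@@H](c2ccc(O)cc2)[C@@H]1c1c(OS(=O)(=O)O)cc(O)c2c(=O)cc(-c3ccc(O)cc3)oc12 | target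

Total step count: 12. Longest linear sequence: 11 steps (steps 1–5 and 7–12, from 1); step 6 is a one-step branch.

Steps least certain to work

Step 8 (key step). Two processes are most likely to go wrong. First, the enolate that racemises C2 may close onto the aldehyde in a 5-exo aldol while carbene addition to the di-ortho-alkoxy aldehyde and attack on the di-ortho-substituted ketone are slow. Second, discrimination between the interconverting C2 enantiomers may be weak, or may erode with time through retro-benzoin reaction. The cause in each case is that the same base must both racemise C2 and generate the carbene, and that both carbonyl groups are hindered. Fallback, from 12 back to 15: ring closure and stereocontrol are decoupled. With no need for racemisation, the achiral 2-(pentafluorophenyl)-6,7-dihydro-5H-pyrrolo[2,1-c][1,2,4]triazol-2-ium tetrafluoroborate and NaOAc in THF would be used, a base too weak to enolise the ketone appreciably, to give the racemic 3-hydroxy ketone F1. SmI2 and equilibration as in step 9 would give the racemic trans ketone F2, and preparative chromatography on a chiral stationary phase would deliver the (2R,3S) enantiomer, which is 15.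

Step 9. Electron transfer may go to the flavone carbonyl instead of the electron-rich ring A ketone, or the samarium enolate may expel the O1 aryloxide (ring opening, which would scramble C2) before it is protonated. The cause is that the ketol carbonyl is a poor acceptor and a free hydroxyl a modest leaving group. Fallback, from 13 back to 15: the C–O bond is broken by a radical path. Methyl chlorooxoacetate, DMAP and pyridine in CH2Cl2 would give the tertiary methyl oxalate F3. Bu3SnH and AIBN in toluene at reflux would fragment it to the captodatively stabilised C3 radical, which abstracts hydrogen; Et3N equilibration would then give 15.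

Step 4. Direct coupling without CO insertion (a diarylmethane), homocoupling of the benzylzinc reagent, or slow turnover at the hindered iodide may dominate. Fallback, from 4 back to 7, without carbon monoxide: Stille coupling with tributyl(1-ethoxyvinyl)stannane (Pd(PPh3)4, toluene, 100 °C) would give the enol ether F4. Brief hydrolysis (1 M HCl, THF, 0 °C) would give the methyl ketone F5. Palladium-catalysed alpha-arylation with 1-(benzyloxy)-4-bromobenzene (Pd2(dba)3, Xantphos, NaOtBu, toluene, 80 °C) would then give 7.

Step 5. Proton exchange between product and unreacted enolate may lead to dibromination and returned ketone, or bromination may occur at C6'' or C3''. Fallback, from 7 back to 12, avoiding halogenation and step 7: Regitz diazo transfer (4-acetamidobenzenesulfonyl azide, DBU, MeCN) would give the alpha-diazo ketone F6. Rh2(OAc)4-catalysed O–H insertion of its carbenoid into phenol 11 (CH2Cl2, rt) would form the O1–C2 bond and give 12 directly.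

Step 12. Over-reduction may occur (hydrogenolytic opening of C2–O1, saturation of C2''=C3''), or the sulfate may hydrolyse as the phenols are unmasked. Fallback, from 16 back to 18, with acid-mediated debenzylation on a protected sulfate: 2,2,2-trichloroethyl chlorosulfate, DMAP and Et3N in THF would give the neutral sulfate diester F7. BCl3 with pentamethylbenzene in CH2Cl2 at −78 °C would remove the benzyl groups to give the pentaphenol F8. Zn and HCO2NH4 in MeOH would release the sulfate and give 18.

Further compounds

F1 | step 8 | racemic 3-hydroxy-3-[5,4'-di-O-benzyl-7-O-(methoxymethyl)apigenin-8-yl]-5,7,4'-tri-O-benzylnaringenin (C3 epimers not distinguished) | O=C1c2c(OCc3ccccc3)cc(OCc3ccccc3)cc2OC(c2ccc(OCc3ccccc3)cc2)C1(O)c1c(OCOC)cc(OCc2ccccc2)c2c(=O)cc(-c3ccc(OCc4ccccc4)cc3)oc12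
F2 | step 8 | racemic trans-3-[5,4'-di-O-benzyl-7-O-(methoxymethyl)apigenin-8-yl]-5,7,4'-tri-O-benzylnaringenin (both enantiomers) | O=C1c2c(OCc3ccccc3)cc(OCc3ccccc3)cc2O[C@@H](c2ccc(OCc3ccccc3)cc2)[C@@H]1c1c(OCOC)cc(OCc2ccccc2)c2c(=O)cc(-c3ccc(OCc4ccccc4)cc3)oc12.O=C1c2c(OCc3ccccc3)cc(OCc3ccccc3)cc2O[C@H](c2ccc(OCc3ccccc3)cc2)[C@H]1c1c(OCOC)cc(OCc2ccccc2)c2c(=O)cc(-c3ccc(OCc4ccccc4)cc3)oc12
F3 | step 9 | (2S,3R)-3-[5,4'-di-O-benzyl-7-O-(methoxymethyl)apigenin-8-yl]-5,7,4'-tri-O-benzylnaringenin-3-yl methyl oxalate | O=C1c2c(OCc3ccccc3)cc(OCc3ccccc3)cc2O[C@@H](c2ccc(OCc3ccccc3)cc2)[C@]1(OC(=O)C(=O)OC)c1c(OCOC)cc(OCc2ccccc2)c2c(=O)cc(-c3ccc(OCc4ccccc4)cc3)oc12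
F4 | step 4 | 8-(1-ethoxyvinyl)-5,4'-di-O-benzyl-7-O-(methoxymethyl)apigenin | C=C(OCC)c1c(OCOC)cc(OCc2ccccc2)c2c(=O)cc(-c3ccc(OCc4ccccc4)cc3)oc12
F5 | step 4 | 8-acetyl-5,4'-di-O-benzyl-7-O-(methoxymethyl)apigenin | CC(=O)c1c(OCOC)cc(OCc2ccccc2)c2c(=O)cc(-c3ccc(OCc4ccccc4)cc3)oc12
F6 | step 5 | 8-{diazo[4-(benzyloxy)phenyl]acetyl}-5,4'-di-O-benzyl-7-O-(methoxymethyl)apigenin | [N-]=[N+]=C(c1ccc(OCc2ccccc2)cc1)C(=O)c1c(OCOC)cc(OCc2ccccc2)c2c(=O)cc(-c3ccc(OCc4ccccc4)cc3)oc12
F7 | step 12 | (2R,3S)-3-{5,4'-di-O-benzyl-7-O-[(2,2,2-trichloroethoxy)sulfonyl]apigenin-8-yl}-5,7,4'-tri-O-benzylnaringenin | O=C1c2c(OCc3ccccc3)cc(OCc3ccccc3)cc2O[C@@H](c2ccc(OCc3ccccc3)cc2)[C@@H]1c1c(OS(=O)(=O)OCC(Cl)(Cl)Cl)cc(OCc2ccccc2)c2c(=O)cc(-c3ccc(OCc4ccccc4)cc3)oc12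
F8 | step 12 | (2R,3S)-3-{7-O-[(2,2,2-trichloroethoxy)sulfonyl]apigenin-8-yl}naringenin | O=C1c2c(O)cc(O)cc2O[C@@H](c2ccc(O)cc2)[C@@H]1c1c(OS(=O)(=O)OCC(Cl)(Cl)Cl)cc(O)c2c(=O)cc(-c3ccc(O)cc3)oc12
A1 | alternative 1 | (2R,3S)-3-[4-(benzyloxy)-2,6-dihydroxy-3-iodophenyl]-5,7,4'-tri-O-benzylnaringenin | O=C1c2c(OCc3ccccc3)cc(OCc3ccccc3)cc2O[C@@H](c2ccc(OCc3ccccc3)cc2)[C@@H]1c1c(O)cc(OCc2ccccc2)c(I)c1O
A2 | alternative 1 | 1-(benzyloxy)-4-ethynylbenzene | C#Cc1ccc(OCc2ccccc2)cc1
A3 | alternative 1 | (2R,3S)-3-(5,4'-di-O-benzylapigenin-8-yl)-5,7,4'-tri-O-benzylnaringenin (same compound as 16) | O=C1c2c(OCc3ccccc3)cc(OCc3ccccc3)cc2O[C@@H](c2ccc(OCc3ccccc3)cc2)[C@@H]1c1c(O)cc(OCc2ccccc2)c2c(=O)cc(-c3ccc(OCc4ccccc4)cc3)oc12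
A4 | alternative 2 | 5-(benzyloxy)-2-[4-(benzyloxy)phenyl]-8-{(E)-2-[4-(benzyloxy)phenyl]ethenyl}-4-oxo-4H-chromen-7-yl 2,2,2-trichloroethyl sulfate | O=c1cc(-c2ccc(OCc3ccccc3)cc2)oc2c(/C=C/c3ccc(OCc4ccccc4)cc3)c(OS(=O)(=O)OCC(Cl)(Cl)Cl)cc(OCc3ccccc3)c12
A5 | alternative 2 | 8-{(2R,3R,4R)-5,7-bis(benzyloxy)-2-[4-(benzyloxy)phenyl]-4-methoxychroman-3-yl}-5-(benzyloxy)-2-[4-(benzyloxy)phenyl]-4-oxo-4H-chromen-7-yl 2,2,2-trichloroethyl sulfate | CO[C@H]1c2c(OCc3ccccc3)cc(OCc3ccccc3)cc2O[C@@H](c2ccc(OCc3ccccc3)cc2)[C@@H]1c1c(OS(=O)(=O)OCC(Cl)(Cl)Cl)cc(OCc2ccccc2)c2c(=O)cc(-c3ccc(OCc4ccccc4)cc3)oc12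
A6 | alternative 3 | 2-[5,4'-di-O-benzyl-7-O-(methoxymethyl)apigenin-8-yl]-3-methoxyprop-2-enoic acid (alkene geometry immaterial) | COC=C(C(=O)O)c1c(OCOC)cc(OCc2ccccc2)c2c(=O)cc(-c3ccc(OCc4ccccc4)cc3)oc12
A7 | alternative 3 | 3,5-bis(benzyloxy)-2-(trimethylsilyl)phenyl trifluoromethanesulfonate | C[Si](C)(C)c1c(OCc2ccccc2)cc(OCc2ccccc2)cc1OS(=O)(=O)C(F)(F)F
A8 | alternative 3 | 5,7-bis(benzyloxy)-3-[5,4'-di-O-benzyl-7-O-(methoxymethyl)apigenin-8-yl]-4H-chromen-4-one | O=c1c(-c2c(OCOC)cc(OCc3ccccc3)c3c(=O)cc(-c4ccc(OCc5ccccc5)cc4)oc23)coc2cc(OCc3ccccc3)cc(OCc3ccccc3)c12
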